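## Structural features

The target joins three units. Ring A is a 2,6,6-trimethylcyclohex-1-ene with a tetrasubstituted alkene. A six-carbon tether C1''–C6'' carries one E-trisubstituted alkene (C3''=C4'', methyl on C4''), and a bis-lactone head completes the molecule.

The head is ring B, a 5,6-dihydro-2H-pyran-2-one (O1, C2 to C6) bearing the tether on C3. It is joined through the single bond C6–C4' to ring C, an oxolan-2-one (O1', C2'(=O), C3'H2, C4'H, C5'H2).

The only stereocentres, C6 (R) and C4' (R), stand next to each other on this freely rotating bond. No ring fusion relays configuration from one to the other.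

C4' is stereogenic only because its two ring arms differ by one atom: C5'H2 is bound to O1' and C3'H2 to C2'. If O1' is removed and C5' is bound to C2', ring C becomes a 3-substituted cyclobutanone with a local mirror plane. This latent symmetry is the feature that the key step exploits.

Ring B opens by E1cB (deprotonation at C5, loss of the C6–O1 carboxylate) and accepts nucleophiles at C4. The alkenes of ring A and of the tether are the first sites attacked by peracids, ozone, halogens and strong acid.

A free hydroxyl on C6 beside ring C is not an innocent intermediate. It can attack C2' and give the isomeric five-membered lactone (oxygen on C6, free C5'–OH).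

The real difficulty is the C6/C4' pair together with the correct assignment of three oxygens to two carbonyl groups. The lipophilic half is a matter of alkene geometry and timing.

## Logic of the disconnections

In one sentence, the route is the catalyst-controlled, desymmetrising Baeyer–Villiger ring expansion of the prochiral cyclobutanone 14 to the bis-lactone 15. The sentence that describes the usual plan (ring-closing metathesis on a homoallylic ester that already holds ring C) does not fit it.

**19 to 17 and 7.**
- Cut: C3–C1'' (sp2–sp3).
- Reason: this is the seam between the oxidised head and the half whose two alkenes are the most oxidisable sites. Cutting here lets every oxidant and halogen act before those alkenes arrive.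
- Gain: a convergent end, with one fragment free of stereocentres and a small head that holds both.
- Demand: a coupling in neutral medium, because ring B does not tolerate strong base. This is met by converting 7 into 18 and needs a halogen on C3, that is 17.

**17 to 15.**
- Cut: C3–Br.
- Reason: the enoate of ring B itself steers a halogen to C3 by addition followed by loss of HBr through the acidic C3–H.
- Gain: the head shrinks to the unsubstituted bis-lactone.
- Demand: bromine must find no better alkene, which holds for 15.

**15 to 14 (key).**
- Cut: C5'–O1'. O1' is removed and C5' is bound to C2'.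
- Reason: the two arms of C4' differ only by this oxygen.
- Gain:
  - Ring C becomes a carbocycle with a mirror plane through C2' and C4'.
  - C4' stops being a stereocentre, so only C6 remains.
  - The four carbons of ring C can be bought as one piece.
  - No intermediate has a free C6–OH beside a lactone.
  - Nothing needs adjusting after the step, because O1' is the only atom added.
- Demand: the forward step must choose between two diastereotopic CH2 groups of equal migratory aptitude and must spare the enoate.

**14 to 12 through 13.**
- Cut: C3=C4. The ketone is masked as its dimethyl ketal.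
- Reason: ring B closes most simply at its alkene.
- Gain: an acyclic ester.
- Demand: the mask must survive nucleophilic and basic steps and come off under acid that ring B tolerates.

**12 to 8 through 11 and 9.**
- Cut: O1–C2 (acyl bond) and C5–C6.
- Reason: C6 is now a lone carbinol between an achiral ring and an allyl group. It can be set by reagent control on an achiral aldehyde with no matched or mismatched case.
- Gain: a commercial cyclobutane.
- Demand: high facial selectivity on an α-branched aldehyde.

**7 to 1 through 6 and 3.**
- Cut: C2''–C3'' and C4''–CH3 (both made in one flask), then the C1'' heteroatom exchange.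
- Reason: the E geometry of C3''=C4'' is the only stereochemical issue in this half, and a syn carbometalation of a terminal alkyne fixes it by mechanism.
- Gain: 3 comes from commercial 1, which already holds ring A, C5'' and C6''.
- Demand: kinetic enolisation of 1 at the methyl group and alkenyl transfer to oxirane with retention.

## Other disconnections considered

**Alternative 1:** (the first that comes to mind) Cut C3=C4 and C5–C6 with ring C already complete.

Forward: allylation of the lactone aldehyde A1 gives the homoallylic alcohol A2. Acylation of its C6–OH with the tether-bearing acrylate unit gives the diene A3, and ring-closing metathesis of A3 closes ring B to 19.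

Grounds against:
- A1 carries its only stereocentre α to the formyl group and a β-acyloxy leaving group (C5'–O1'). Enolisation threatens C4' by epimerisation and by E1cB opening of ring C.
- A2 has the free C6–OH placed to attack C2', so translactonisation is an open equilibrium.
- C6 must be set next to a small, weakly biasing centre.
- The metathesis has to engage a 1,1-disubstituted electron-poor alkene in the presence of the polyene.
- The tether must first be elaborated to the acid level, which lengthens the linear sequence.

**Alternative 2:** Cut C6–C4'.

Forward key step: allylboration of the aldehyde A4 with the E-configured γ-(silyloxymethyl)allylboronate A5. The closed chair transition state should give the anti adduct A6 with both centres at once, and the target does map onto the anti series.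

Grounds against:
- The stereochemical logic is strong, but the adduct is far from the target.
- The vinyl group must be hydroborated and raised to the acid level to become C3'/C2'.
- Three hydroxyl functions must be kept apart to avoid the wrong lactone.
- Ring B still needs oxidation at C4 and a Z-selective trisubstituted olefination.
- The head would take roughly twice as many operations, most of them redox and protecting-group steps.

**Alternative 3:** Cut C3=C4 and tie C4 to C3' in a cyclopentene, so that C6 and C4' are ring neighbours.

Forward: the trans alcohol A7 is inverted at C6 by a Mitsunobu reaction with acrylic acid to the cis acrylate A8. Ring-rearrangement metathesis of A8 opens the carbocycle and closes ring B to A9. Hydroboration of the vinyl group, oxidation, debenzylation and lactonisation then lead to 15.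

Grounds against:
- Mapping shows that O on C6 and the CH2O arm on C4' must be cis, whereas the accessible building block is trans. Hence the inversion, on an alcohol that can eliminate to a cyclopentadiene.
- The cyclopentene has little strain to drive ring opening, and the catalyst must start at an alkene flanked by a branched carbon.
- The key step creates no stereocentre.
- Four redox or deprotection operations on a substrate with an enoate follow it, whereas the chosen key step ends at the final oxidation level.

Key step: step 9

Assumption: the sense of induction of the phosphoric acid in step 9 is carried over from simple 3-substituted cyclobutanones, with the substituent in the place of C6, and the (S)-acid is written on that ground. The antipodal acid is equally accessible.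

## Steps

**Step 1**
Reactants: 1 dihydro-β-ionone [4-(2,6,6-trimethylcyclohex-1-en-1-yl)butan-2-one]
Product: 3 2-(but-3-yn-1-yl)-1,3,3-trimethylcyclohex-1-ene, via enol phosphate 2 (not isolated)
Conditions: LiN(i-Pr)2 (1.1 equiv), THF, −78 °C; ClP(O)(OEt)2, −78 °C → rt; then LiN(i-Pr)2 (2.3 equiv), THF, −78 °C → rt; H2O
Reagents that add atoms: diethyl chlorophosphate, CCOP(=O)(Cl)OCC (its atoms stand in 2 only and leave again on the way to 3)
Why: Methyl ketone to terminal alkyne conversion through the enol phosphate: kinetic deprotonation at the methyl group, O-phosphorylation and base-induced loss of diethyl phosphate. The excess amide holds 3 as its acetylide, which blocks isomerisation to the allene, and ring A offers no acidic or electrophilic site.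

**Step 2**
Reactants: 3 2-(but-3-yn-1-yl)-1,3,3-trimethylcyclohex-1-ene
Product: 6 (E)-4-methyl-6-(2,6,6-trimethylcyclohex-1-en-1-yl)hex-3-en-1-ol, via alkenylalane 4 (not isolated), via lithium alanate 5 (not isolated)
Conditions: Me3Al (2 equiv), Cp2ZrCl2 (0.2 equiv), CH2Cl2, 0 °C → rt; volatiles removed; hexane, n-BuLi (1 equiv), 0 °C; ethylene oxide (3 equiv), THF, 0 °C → rt; aqueous work-up
Reagents that add atoms: trimethylaluminium, C[Al](C)C (methyl on C4''; Al in 4 and 5 only); ethylene oxide, C1CO1 (C1'', C2'' and O); n-butyllithium, [Li]CCCC (in 5 only)
Why: Negishi carboalumination: methyl and aluminium add syn across the alkyne with aluminium on the terminal carbon, so the methyl group lands on C4'' and the E geometry of C3''=C4'' is fixed by mechanism. The ate complex 5 is nucleophilic enough to open ethylene oxide by alkenyl transfer with retention, a known way to E-homoallylic alcohols. The tetrasubstituted alkene of ring A is too hindered to be carbometalated.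

**Step 3**
Reactants: 6 (E)-4-methyl-6-(2,6,6-trimethylcyclohex-1-en-1-yl)hex-3-en-1-ol
Product: 7 2-[(E)-6-iodo-3-methylhex-3-en-1-yl]-1,3,3-trimethylcyclohex-1-ene
Conditions: I2, PPh3, imidazole, CH2Cl2, 0 °C → rt
Reagents that add atoms: iodine, II
Why: Appel-type iodination by SN2 displacement of the alkoxyphosphonium ion at a primary carbon. The buffered, near-neutral medium is routinely used on polyprenyl alcohols and should leave both alkenes and the E geometry alone.

**Step 4**
Reactants: 8 methyl 3,3-dimethoxycyclobutane-1-carboxylate
Product: 9 3,3-dimethoxycyclobutane-1-carbaldehyde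
Conditions: i-Bu2AlH (1.05 equiv), CH2Cl2, −78 °C; aq potassium sodium tartrate
Reagents that add atoms: none
Why: Partial reduction of an ester: at −78 °C the tetrahedral aluminium hemiacetal persists until work-up, so the aldehyde appears only after the hydride is gone. 9 has no stereocentre and the ketal is inert to the hydride.

**Step 5**
Reactants: 9 3,3-dimethoxycyclobutane-1-carbaldehyde
Product: 11 (R)-1-(3,3-dimethoxycyclobutyl)but-3-en-1-ol, via borinate 10 (not isolated)
Conditions: (+)-Ipc2B(allyl) (from (−)-α-pinene, 1 M in pentane, 1.2 equiv), Et2O, −78 °C; then 3 M NaOH, 30% H2O2, 0 °C → rt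
Reagents that add atoms: (+)-B-allyldiisopinocampheylborane, C=CCB([C@H]1C[C@H]2C[C@@H]([C@@H]1C)C2(C)C)[C@H]1C[C@H]2C[C@@H]([C@@H]1C)C2(C)C
Why: Brown allylation: the allyl group is delivered through a closed chair transition state in which the isopinocampheyl groups of the (−)-α-pinene-derived reagent expose the Re face of the aldehyde. For an α-branched aldehyde (ring carbon ranks above the allyl CH2) this gives the R carbinol, the future C6. The ketal tolerates the borane and the basic peroxide work-up.

**Step 6**
Reactants: 11 (R)-1-(3,3-dimethoxycyclobutyl)but-3-en-1-ol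
Product: 12 (R)-1-(3,3-dimethoxycyclobutyl)but-3-en-1-yl acrylate
Conditions: acryloyl chloride, Et3N, DMAP (cat.), CH2Cl2, 0 °C
Reagents that add atoms: acryloyl chloride, C=CC(=O)Cl
Why: O-Acylation of a secondary alcohol with an acid chloride. The C6–O bond is not broken, so the configuration is kept.

**Step 7**
Reactants: 12 (R)-1-(3,3-dimethoxycyclobutyl)but-3-en-1-yl acrylate
Product: 13 (R)-6-(3,3-dimethoxycyclobutyl)-5,6-dihydro-2H-pyran-2-one
Conditions: second-generation Grubbs catalyst RuCl2(=CHPh)(PCy3)(SIMes) (3 mol %), CH2Cl2 (0.01 M), reflux
Reagents that add atoms: none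
Why: Ring-closing metathesis: the catalyst loads on the terminal alkene of the allyl group and closes onto the acrylate, driven by loss of ethylene and formation of the conjugated six-membered lactone. The reaction is well precedented for acrylates of homoallylic alcohols, and dilution suppresses dimerisation.

**Step 8**
Reactants: 13 (R)-6-(3,3-dimethoxycyclobutyl)-5,6-dihydro-2H-pyran-2-one
Product: 14 (R)-6-(3-oxocyclobutyl)-5,6-dihydro-2H-pyran-2-one
Conditions: 2 M HCl, THF, rt
Reagents that add atoms: water, O
Why: Acid hydrolysis of a dimethyl ketal. Cyclobutanone ketals hydrolyse more slowly than unstrained ones, hence aqueous mineral acid. Ring B tolerates it, and if it opened, the Z-configured hydroxy acid would reclose on its own with C6 untouched.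

**Step 9**
Reactants: 14 (R)-6-(3-oxocyclobutyl)-5,6-dihydro-2H-pyran-2-one
Product: 15 (6R)-6-[(3R)-5-oxooxolan-3-yl]-5,6-dihydro-2H-pyran-2-one
Conditions: (S)-3,3'-di(pyren-1-yl)-H8-BINOL hydrogen phosphate (10 mol %), 30% aq H2O2 (1.5 equiv), CHCl3, −40 °C
Reagents that add atoms: hydrogen peroxide, OO
Why: Baeyer–Villiger oxidation run as a catalytic desymmetrisation of a 3-substituted cyclobutanone, a known reaction type with chiral phosphoric acids and aqueous H2O2. The acid binds ketone and peroxide together (P–OH to C=O, P=O to HOOH) and delivers the tetrahedral peroxyhemiketal at C2'. In the product-determining 1,2-shift, the C–C bond antiperiplanar to the O–O bond migrates to oxygen with loss of water, and release of four-ring strain makes this fast at −40 °C, so the enoate of ring B, the only other electrophile, is left alone. Ring C is closed by ring expansion (four- to five-membered, O1' inserted between C2' and C5') and not by a cyclisation, so no lactonisation regiochemistry and no free C6–OH arise. Both migration candidates are CH2 groups of equal aptitude, so the constitution is the same whichever moves and the choice decides only the configuration at C4'. C4' is controlled by the chiral pocket of the catalyst, which fixes the rotamer about the C2'–OOH bond and thereby which diastereotopic arm lies anti to O–O; the resident C6 centre is a secondary, matched or mismatched, influence. C6 is not touched. The C4' epimer is a diastereomer and should be removable by chromatography or crystallisation, so optical purity rests on step 5.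

**Step 10**
Reactants: 15 (6R)-6-[(3R)-5-oxooxolan-3-yl]-5,6-dihydro-2H-pyran-2-one
Product: 17 (6R)-3-bromo-6-[(3R)-5-oxooxolan-3-yl]-5,6-dihydro-2H-pyran-2-one, via dibromide 16 (not isolated)
Conditions: Br2 (1.05 equiv), CH2Cl2, 0 °C → rt; then Et3N (1.2 equiv), 0 °C → rt
Reagents that add atoms: bromine, BrBr
Why: Bromination–dehydrobromination of an enoate: anti addition of Br2 to C3=C4, the only alkene in 15, then loss of HBr through the acidic C3–H with departure of the C4 bromide, which leaves bromine on C3. The sequence is known for the parent 5,6-dihydropyran-2-one. Triethylamine is too weak to deprotonate C5, so C6 and C4' are not at risk.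

**Step 11**
Reactants: 7 2-[(E)-6-iodo-3-methylhex-3-en-1-yl]-1,3,3-trimethylcyclohex-1-ene; 17 (6R)-3-bromo-6-[(3R)-5-oxooxolan-3-yl]-5,6-dihydro-2H-pyran-2-one
Product: 19 (6R)-3-[(3E)-4-methyl-6-(2,6,6-trimethylcyclohex-1-en-1-yl)hex-3-en-1-yl]-6-[(3R)-5-oxooxolan-3-yl]-5,6-dihydro-2H-pyran-2-one (target), via alkylzinc iodide 18 (not isolated)
Conditions: 7, Zn dust (activated by BrCH2CH2Br and Me3SiCl), LiCl, THF, 40 °C; then 17, PdCl2(dppf) (5 mol %), THF, rt → 40 °C
Reagents that add atoms: zinc, [Zn] (in 18 only; no reagent atom remains in 19)
Why: Negishi coupling (sp3–sp2): zinc inserts into the primary iodide, the electron-poor C3–Br bond adds quickly to zerovalent palladium, and the wide bite angle of dppf favours reductive elimination over β-hydride elimination; couplings of α-halo enones and enoates with alkylzinc halides are known. Alkylzinc halides do not attack lactones or enoates without a catalyst and the medium is neutral. No stereocentre or alkene geometry takes part in the bond formation.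

## Compound list

1 | dihydro-β-ionone, 4-(2,6,6-trimethylcyclohex-1-en-1-yl)butan-2-one | CC1=C(CCC(C)=O)C(C)(C)CCC1 | starting material
2 | diethyl 4-(2,6,6-trimethylcyclohex-1-en-1-yl)but-1-en-2-yl phosphate | CC1=C(CCC(=C)OP(=O)(OCC)OCC)C(C)(C)CCC1 | intermediate
3 | 2-(but-3-yn-1-yl)-1,3,3-trimethylcyclohex-1-ene | CC1=C(CCC#C)C(C)(C)CCC1 | intermediate
4 | (E)-dimethyl[2-methyl-4-(2,6,6-trimethylcyclohex-1-en-1-yl)but-1-en-1-yl]alane | CC1=C(CC/C(C)=C/[Al](C)C)C(C)(C)CCC1 | intermediate
5 | lithium (E)-butyldimethyl[2-methyl-4-(2,6,6-trimethylcyclohex-1-en-1-yl)but-1-en-1-yl]alanate | CC1=C(CC/C(C)=C/[Al-](C)(C)CCCC)C(C)(C)CCC1.[Li+] | intermediate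
6 | (E)-4-methyl-6-(2,6,6-trimethylcyclohex-1-en-1-yl)hex-3-en-1-ol | CC1=C(CC/C(C)=C/CCO)C(C)(C)CCC1 | intermediate
7 | 2-[(E)-6-iodo-3-methylhex-3-en-1-yl]-1,3,3-trimethylcyclohex-1-ene | CC1=C(CC/C(C)=C/CCI)C(C)(C)CCC1 | intermediate
8 | methyl 3,3-dimethoxycyclobutane-1-carboxylate | COC(=O)C1CC(OC)(OC)C1 | starting material
9 | 3,3-dimethoxycyclobutane-1-carbaldehyde | O=CC1CC(OC)(OC)C1 | intermediate
10 | (R)-1-(3,3-dimethoxycyclobutyl)but-3-en-1-yl diisopinocampheylborinate | C=CC[C@@H](OB([C@H]1C[C@H]2C[C@@H]([C@@H]1C)C2(C)C)[C@H]1C[C@H]2C[C@@H]([C@@H]1C)C2(C)C)C1CC(OC)(OC)C1 | intermediate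
11 | (R)-1-(3,3-dimethoxycyclobutyl)but-3-en-1-ol | C=CC[C@@H](O)C1CC(OC)(OC)C1 | intermediate
12 | (R)-1-(3,3-dimethoxycyclobutyl)but-3-en-1-yl acrylate | C=CC[C@@H](OC(=O)C=C)C1CC(OC)(OC)C1 | intermediate
13 | (R)-6-(3,3-dimethoxycyclobutyl)-5,6-dihydro-2H-pyran-2-one | O=C1C=CC[C@H](C2CC(OC)(OC)C2)O1 | intermediate
14 | (R)-6-(3-oxocyclobutyl)-5,6-dihydro-2H-pyran-2-one | O=C1C=CC[C@H](C2CC(=O)C2)O1 | intermediate
15 | (6R)-6-[(3R)-5-oxooxolan-3-yl]-5,6-dihydro-2H-pyran-2-one | O=C1C=CC[C@H]([C@H]2COC(=O)C2)O1 | intermediate
16 | (6R)-3,4-dibromo-6-[(3R)-5-oxooxolan-3-yl]oxan-2-one (3,4-trans, both anti adducts; C3 and C4 left open) | O=C1C(Br)C(Br)C[C@H]([C@H]2COC(=O)C2)O1 | intermediate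
17 | (6R)-3-bromo-6-[(3R)-5-oxooxolan-3-yl]-5,6-dihydro-2H-pyran-2-one | O=C1C(Br)=CC[C@H]([C@H]2COC(=O)C2)O1 | intermediate
18 | (E)-[4-methyl-6-(2,6,6-trimethylcyclohex-1-en-1-yl)hex-3-en-1-yl]zinc iodide | CC1=C(CC/C(C)=C/CC[Zn]I)C(C)(C)CCC1 | intermediate
19 | (6R)-3-[(3E)-4-methyl-6-(2,6,6-trimethylcyclohex-1-en-1-yl)hex-3-en-1-yl]-6-[(3R)-5-oxooxolan-3-yl]-5,6-dihydro-2H-pyran-2-one | CC1=C(CC/C(C)=C/CCC2=CC[C@H]([C@H]3COC(=O)C3)OC2=O)C(C)(C)CCC1 | target

## Step count and least certain steps

Total: 11 steps. Longest linear sequence: 8 steps (8 to 19, steps 4 to 11). The tether branch has 3 steps before the coupling.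

**Step 9 (key step).**
Most likely failure: poor discrimination between the two diastereotopic CH2 arms. The substituent on C4' is a branched alkyl group rather than the flat aryl group that fits this catalyst class best. The resident C6 centre may also form a mismatched pair or reverse the expected sense. An unselective run would still give only the two C4' epimers, and the configuration can be checked at 17, whose bromine atom should allow a crystallographic assignment.

Fallback (covalent auxiliary in place of a catalyst), from 13 back to 15, bypassing step 8:
- Acid-catalysed transketalisation of 13 with anti-pentane-2,4-diol (the enantiomer that furnishes 15) gives the chiral spiroketal F1, a single isomer because the diol is C2-symmetric.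
- SnCl4 opens one ketal C–O bond at very low temperature in CH2Cl2, and m-chloroperbenzoic acid adds to the oxocarbenium ion.
- The bound chiral alkoxy group decides which arm migrates, and hydrolysis sets 15 free.
- The peracid is admissible here because the enoate is the only alkene. Both antipodes of the diol are available.

**Step 11.**
Most likely failure: slow or incomplete zinc insertion with protonation of the organometal, reduction of the C3–Br bond, or β-hydride elimination after transmetalation. The alkyl partner is homoallylic and the halide sits on a hindered, electron-poor alkene.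

Fallback (C3 substituent built into ring B rather than coupled on), from 7 and 11 back to 19:
- Triethyl phosphonoacetate is alkylated with 7 (NaH, DMF) to the phosphonate F2.
- Horner–Wadsworth–Emmons reaction with aqueous formaldehyde (K2CO3) gives the 2-alkylacrylate F3, and LiOH gives the acid F4.
- DCC/DMAP esterification with 11 gives the diene ester F5.
- Ring-closing metathesis with RuCl2(=CHPh)(PCy3)(SIMes) gives the 3-alkyl lactone ketal F6, and aqueous acid gives the cyclobutanone F7.
- The conditions of step 9, which contain no peracid and should spare the two alkenes, give 19.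

**Step 2.**
Most likely failure: transfer of butyl or methyl instead of the alkenyl group to oxirane, or Lewis-acid-induced oligomerisation of oxirane, because the alanate carries four different transferable or activating ligands.

Fallback (two carbons added by cross-coupling instead of epoxide opening), from 3 through 4 back to 6:
- The alane 4 is coupled with vinyl bromide (Pd(PPh3)4, ZnCl2, THF) to the E-diene F8.
- 9-BBN-H adds to the terminal, monosubstituted double bond only and gives the homoallylic borane F9.
- NaBO3 oxidation gives 6.

**Step 10.**
Most likely failure: sluggish addition of bromine to the electron-poor C3=C4 bond, followed on forcing by further elimination toward the 2-pyranone or E1cB opening at C5/C6 by the amine.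

Fallback (nucleophile-catalysed α-halogenation instead of addition–elimination), from 15 back to 19:
- I2 with pyridine or DMAP in CH2Cl2 works by conjugate addition of the amine, iodination of the enolate and loss of the amine. It gives the 3-iodo lactone F10.
- F10 enters the coupling with 18 under the conditions of step 11.

## Further compounds

F1 | step 9 | (R)-6-(trans-6,8-dimethyl-5,9-dioxaspiro[3.5]nonan-2-yl)-5,6-dihydro-2H-pyran-2-one (the SMILES omits the configuration of the diol unit) | CC1CC(C)OC2(O1)CC(C2)[C@H]1CC=CC(=O)O1
F2 | step 11 | ethyl (E)-2-(diethoxyphosphoryl)-6-methyl-8-(2,6,6-trimethylcyclohex-1-en-1-yl)oct-5-enoate (C2 racemic) | CC1=C(CC/C(C)=C/CCC(C(=O)OCC)P(=O)(OCC)OCC)C(C)(C)CCC1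
F3 | step 11 | ethyl (E)-6-methyl-2-methylidene-8-(2,6,6-trimethylcyclohex-1-en-1-yl)oct-5-enoate | CC1=C(CC/C(C)=C/CCC(=C)C(=O)OCC)C(C)(C)CCC1
F4 | step 11 | (E)-6-methyl-2-methylidene-8-(2,6,6-trimethylcyclohex-1-en-1-yl)oct-5-enoic acid | CC1=C(CC/C(C)=C/CCC(=C)C(=O)O)C(C)(C)CCC1
F5 | step 11 | (R)-1-(3,3-dimethoxycyclobutyl)but-3-en-1-yl (E)-6-methyl-2-methylidene-8-(2,6,6-trimethylcyclohex-1-en-1-yl)oct-5-enoate | CC1=C(CC/C(C)=C/CCC(=C)C(=O)O[C@H](CC=C)C2CC(OC)(OC)C2)C(C)(C)CCC1
F6 | step 11 | (R)-6-(3,3-dimethoxycyclobutyl)-3-[(3E)-4-methyl-6-(2,6,6-trimethylcyclohex-1-en-1-yl)hex-3-en-1-yl]-5,6-dihydro-2H-pyran-2-one | CC1=C(CC/C(C)=C/CCC2=CC[C@H](C3CC(OC)(OC)C3)OC2=O)C(C)(C)CCC1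
F7 | step 11 | (R)-3-[(3E)-4-methyl-6-(2,6,6-trimethylcyclohex-1-en-1-yl)hex-3-en-1-yl]-6-(3-oxocyclobutyl)-5,6-dihydro-2H-pyran-2-one | CC1=C(CC/C(C)=C/CCC2=CC[C@H](C3CC(=O)C3)OC2=O)C(C)(C)CCC1
F8 | step 2 | 1,3,3-trimethyl-2-[(E)-3-methylhexa-3,5-dien-1-yl]cyclohex-1-ene | CC1=C(CC/C(C)=C/C=C)C(C)(C)CCC1
F9 | step 2 | 9-[(E)-4-methyl-6-(2,6,6-trimethylcyclohex-1-en-1-yl)hex-3-en-1-yl]-9-borabicyclo[3.3.1]nonane | CC1=C(CC/C(C)=C/CCB2C3CCCC2CCC3)C(C)(C)CCC1
F10 | step 10 | (6R)-3-iodo-6-[(3R)-5-oxooxolan-3-yl]-5,6-dihydro-2H-pyran-2-one | O=C1C(I)=CC[C@H]([C@H]2COC(=O)C2)O1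
A1 | alternative 1 | (R)-5-oxooxolane-3-carbaldehyde | O=C[C@H]1COC(=O)C1
A2 | alternative 1 | (4R)-4-[(1R)-1-hydroxybut-3-en-1-yl]oxolan-2-one | C=CC[C@@H](O)[C@H]1COC(=O)C1
A3 | alternative 1 | (1R)-1-[(3R)-5-oxooxolan-3-yl]but-3-en-1-yl (E)-6-methyl-2-methylidene-8-(2,6,6-trimethylcyclohex-1-en-1-yl)oct-5-enoate | CC1=C(CC/C(C)=C/CCC(=C)C(=O)O[C@H](CC=C)[C@H]2COC(=O)C2)C(C)(C)CCC1
A4 | alternative 2 | 3-[(4-methoxybenzyl)oxy]propanal | O=CCCOCc1ccc(OC)cc1
A5 | alternative 2 | (E)-tert-butyldimethyl{[4-(4,4,5,5-tetramethyl-1,3,2-dioxaborolan-2-yl)but-2-en-1-yl]oxy}silane | CC1(C)OB(C/C=C/CO[Si](C)(C)C(C)(C)C)OC1(C)C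
A6 | alternative 2 | (3R,4R)-4-{[(tert-butyldimethylsilyl)oxy]methyl}-1-[(4-methoxybenzyl)oxy]hex-5-en-3-ol | C=C[C@H](CO[Si](C)(C)C(C)(C)C)[C@H](O)CCOCc1ccc(OC)cc1
A7 | alternative 3 | (1S,2R)-2-[(benzyloxy)methyl]cyclopent-3-en-1-ol | O[C@H]1CC=C[C@@H]1COCc1ccccc1
A8 | alternative 3 | (1R,2R)-2-[(benzyloxy)methyl]cyclopent-3-en-1-yl acrylate | C=CC(=O)O[C@@H]1CC=C[C@@H]1COCc1ccccc1
A9 | alternative 3 | (6R)-6-[(2R)-1-(benzyloxy)but-3-en-2-yl]-5,6-dihydro-2H-pyran-2-one | O=C1C=CC[C@H]([C@@H](COCc2ccccc2)C=C)O1
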